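Locants: oxolane O1, C2 (aryl), C3 (carries C9H2–O), C4 (carries C7'H2–aryl), C5 (CH2). Cuts, in order: the ester bond C9O–C(=O); then, with the C9 oxygen re-bonded to C7' and C5 raised to C=O, the C4–C7' bond; then the ether O–C7'; last C2–C3 and O1–C5.
Enabling feature: the C9 arm on C3 and the C7' arm on C4 sit on the same face of the oxolane. C3–C9–O–C7'–C4 can therefore exist as a second five-membered ring cis-fused across C3–C4 to ring O1–C2–C3–C4–C5, and C4, once alpha to a C5 carbonyl, can carry a diazo group.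
Forward: the lactone ring closes first (succinate aldol with O-tosylvanillin, then O1–C5 lactonisation). The C9 oxygen is then benzylated, and the second ring closes by carbenoid insertion into the O–C7'H2 group.
C5=O is then taken down to CH2 and the C7'–O bond is cleaved reductively in one ionic-hydrogenation pot. The phenols are freed and the C9 ester is made last.
Stereochemistry: C2 and C3 come from an (R)-4-benzyloxazolidinone boron aldol (syn aldol, hence 2,3-trans lactone). C4 follows from the obligatory cis ring fusion, and C7' is transient.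
Electronic switch: a tosylate keeps the benzylic C2–O1 bond closed, while a silyl ether lets the benzylic C7'–O bond ionise.

Key step: step 11

Assumption: the drawn enantiomer is read as (2R,3S,4S), which calls for the (R)-auxiliary. C7' of the bicyclic intermediates is drawn with its aryl group endo, although either epimer would serve.

Step 1
Reactants: 1 vanillin
Product: 2 4-formyl-2-methoxyphenyl 4-methylbenzenesulfonate (O-tosylvanillin)
Conditions: TsCl, Et3N, DMAP (cat.), CH2Cl2, 0 °C to rt
Reagents that add atoms: p-toluenesulfonyl chloride, Cc1ccc(cc1)S(=O)(=O)Cl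
Why: O-Sulfonylation of a phenol is routine, and the aryl tosylate should outlast peroxide, borane, amide base and aluminium hydride while making this ring a poor stabiliser of a benzylic cation.

Step 2
Reactants: 3 (R)-4-benzyl-1,3-oxazolidin-2-one; 4 methyl 4-chloro-4-oxobutanoate
Product: 6 methyl 4-[(4R)-4-benzyl-2-oxo-1,3-oxazolidin-3-yl]-4-oxobutanoate, via lithium oxazolidinide 5 (not isolated)
Conditions: n-BuLi, THF, −78 °C; then 4, −78 to 0 °C
Reagents that add atoms: n-butyllithium, [Li]CCCC (lithium in 5 only)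
Why: N-Acylation of the lithiated auxiliary, in which the acid chloride end of 4 reacts far faster than its methyl ester and the stereocentre of 3 is not involved.

Step 3
Reactants: 6 succinyl imide; 2 O-tosylvanillin
Product: 9 (4R)-4-benzyl-3-({(2R,3R)-2-[3-methoxy-4-(tosyloxy)phenyl]-5-oxooxolan-3-yl}carbonyl)-1,3-oxazolidin-2-one, via boron enolate 7 (not isolated), via syn aldol 8 (not isolated)
Conditions: Bu2BOTf, iPr2NEt, CH2Cl2, −78 to 0 °C; 2, −78 to 0 °C; H2O2, pH 7 buffer, MeOH, 0 °C; then p-TsOH (cat.), CH2Cl2, rt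
Reagents that add atoms: dibutylboron triflate, CCCCB(CCCC)OS(=O)(=O)C(F)(F)F (boron unit in 7 only)
Why: Evans syn aldol reaction: soft enolisation occurs only next to the imide and gives the Z-boron enolate 7, which meets the aldehyde in a chair-like six-membered transition state on the face away from the benzyl group of the (R)-auxiliary, setting C3 and C2 (both R in 8), after which the benzylic hydroxyl closes on the methyl ester (5-exo-trig lactonisation) to the 2,3-trans lactone.

Step 4
Reactants: 9 lactone imide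
Product: 11 (2R,3R)-2-[3-methoxy-4-(tosyloxy)phenyl]-5-oxooxolane-3-carboxylic acid, via peroxy acid 10 (not isolated)
Conditions: LiOH, H2O2, THF–H2O, 0 °C; Na2SO3; aq. HCl
Reagents that add atoms: hydrogen peroxide, OO (as LiOOH; one oxygen stays in the CO2H group)
Why: Hydroperoxide cleavage of an N-acyloxazolidinone attacks the exocyclic imide carbonyl selectively, sulfite reduces peroxy acid 10, any lactone opened by hydroxide can only reclose to the same five-membered ring on acidification, and neither stereocentre should be enolised at 0 °C.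

Step 5
Reactants: 11 lactone acid
Product: 12 (4S,5R)-4-(hydroxymethyl)-5-[3-methoxy-4-(tosyloxy)phenyl]oxolan-2-one
Conditions: BH3·SMe2, THF, 0 °C to rt; MeOH
Reagents that add atoms: none
Why: Chemoselective borane reduction of a carboxylic acid (through the acyloxyborane) leaves lactone and sulfonate alone, and the base-free medium should prevent migration of the lactone acyl group to the new primary hydroxyl.

Step 6
Reactants: 1 vanillin
Product: 13 4-[(tert-butyldimethylsilyl)oxy]-3-methoxybenzaldehyde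
Conditions: TBSCl, imidazole, DMF, rt
Reagents that add atoms: tert-butyldimethylsilyl chloride, CC(C)(C)[Si](C)(C)Cl
Why: Imidazole-promoted silylation of a phenol gives a silyl ether that keeps this ring electron-rich and is fluoride-labile.

Step 7
Reactants: 13 silylated vanillin
Product: 14 {4-[(tert-butyldimethylsilyl)oxy]-3-methoxyphenyl}methanol
Conditions: NaBH4, MeOH, 0 °C
Reagents that add atoms: none
Why: Borohydride reduction of an aromatic aldehyde is fast at 0 °C, so the aryl silyl ether should not be methanolysed.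

Step 8
Reactants: 14 benzylic alcohol
Product: 15 4-[(tert-butyldimethylsilyl)oxy]-3-methoxybenzyl 2,2,2-trichloroacetimidate
Conditions: Cl3CCN, DBU (cat.), CH2Cl2, 0 °C
Reagents that add atoms: trichloroacetonitrile, N#CC(Cl)(Cl)Cl
Why: Base-catalysed addition of an alcohol to trichloroacetonitrile, the imidate formation routinely used for p-methoxybenzyl transfer reagents.

Step 9
Reactants: 12 hydroxymethyl lactone; 15 imidate
Product: 16 (4S,5R)-4-[({4-[(tert-butyldimethylsilyl)oxy]-3-methoxybenzyl}oxy)methyl]-5-[3-methoxy-4-(tosyloxy)phenyl]oxolan-2-one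
Conditions: La(OTf)3 (5 mol %), toluene, 0 °C to rt
Reagents that add atoms: none
Why: Acid-catalysed trichloroacetimidate benzylation hands the electron-rich benzyl group to the primary hydroxyl in an SN1-like manner, is driven by formation of trichloroacetamide, and avoids the alkoxide that would trigger translactonisation.

Step 10
Reactants: 16 lactone ether
Product: 19 (4S,5R)-3-diazo-4-[({4-[(tert-butyldimethylsilyl)oxy]-3-methoxybenzyl}oxy)methyl]-5-[3-methoxy-4-(tosyloxy)phenyl]oxolan-2-one, via lithium enolate 17 (not isolated), via trifluoroacetyl lactone 18 (not isolated)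
Conditions: LiN(SiMe3)2, THF, −78 °C; CF3CO2CH2CF3, −78 °C; 5% aq. HCl work-up; then MsN3, Et3N, H2O (1 equiv), MeCN, rt
Reagents that add atoms: methanesulfonyl azide, CS(=O)(=O)N=[N+]=[N-] (N2 in 19); lithium bis(trimethylsilyl)amide, [Li]N([Si](C)(C)C)[Si](C)(C)C (lithium in 17 only); 2,2,2-trifluoroethyl trifluoroacetate, O=C(OCC(F)(F)F)C(F)(F)F (CF3CO in 18 only)
Why: Regitz-type deacylative diazo transfer: the lactone is too weakly acidic for direct transfer, so its enolate 17 is C-trifluoroacetylated and the activated dicarbonyl 18 takes the diazo group from the sulfonyl azide and sheds the trifluoroacetyl group as its N-sulfonyl amide, while C2 and C3 are not enolisable and the tosylate and silyl ether carry no acidic or electrophilic site that competes at −78 °C.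

Step 11
Reactants: 19 diazo lactone
Product: 21 (1R,2S,5S,6R)-2-{4-[(tert-butyldimethylsilyl)oxy]-3-methoxyphenyl}-6-[3-methoxy-4-(tosyloxy)phenyl]-3,7-dioxabicyclo[3.3.0]octan-8-one, via rhodium carbenoid 20 (not isolated)
Conditions: Rh2(OAc)4 (2 mol %), CH2Cl2, reflux, slow addition of 19
Reagents that add atoms: dirhodium tetraacetate, CC(=O)[O-].CC(=O)[O-].CC(=O)[O-].CC(=O)[O-].[Rh+2].[Rh+2] (metal in 20 only)
Why: Rh2(OAc)4, a divalent rhodium carboxylate, expels N2 from 19 to give the electrophilic carbenoid 20 at C4, which takes up the hydridic C7'–H bond in a concerted, asynchronous three-centre transition state and releases the catalyst. The closest known reaction type is exactly this one, the intramolecular C–H insertion of alpha-diazo-gamma-butyrolactones into benzylic ether C–H bonds that delivers furofuranones. The single ring closed, C3–C9–O–C7'–C4, forms in the 1,5-insertion mode, the only unstrained ring size within reach of C4. C4 is set by the substrate, because the tether hangs from C3 on one face and a bicyclo[3.3.0]octane can only be cis-fused, so C7' ends up cis to C9 and trans to the C2 aryl group fixed in step 3; at C7' the aryl group is expected endo by analogy with this substrate class, and either outcome serves because C7' becomes CH2 in step 13. The selectivity needed is insertion over the 1,2-shift of the C3 hydrogen to the carbenoid carbon (butenolide), over attack on the arenes and over carbene dimerisation; the C7'–H bond is doubly activated by the ether oxygen and the 4-silyloxy-3-methoxyphenyl ring, the tosylated ring is electron-poor and remote, and slow addition keeps the diazo concentration low.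

Step 12
Reactants: 21 furofuranone
Product: 22 lactol of 21 (C5–OH as both anomers with C2/C3/C4/C7' as in 21)
Conditions: iBu2AlH (1.2 equiv), CH2Cl2, −78 °C; aq. potassium sodium tartrate
Reagents that add atoms: none
Why: Partial reduction of a gamma-lactone to the lactol works because the tetrahedral aluminium alkoxide persists at −78 °C, sulfonate and silyl ether are inert to the hydride, and the new C5 centre is unselective but vanishes in the next step.

Step 13
Reactants: 22 lactol
Product: 24 {(2R,3S,4S)-4-{4-[(tert-butyldimethylsilyl)oxy]-3-methoxybenzyl}-2-[3-methoxy-4-(tosyloxy)phenyl]oxolan-3-yl}methanol, via furofuran 23 (not isolated)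
Conditions: Et3SiH (6 equiv), BF3·OEt2 (3 equiv), CH2Cl2, −78 °C, then to 0 °C; aq. NaHCO3
Reagents that add atoms: none
Why: Ionic hydrogenation (Kursanov–Parnes type): BF3 first ionises the lactol to the C5 oxocarbenium ion, which the silane reduces at −78 °C to furofuran 23, and on warming only the C7'–O bond, whose cation is stabilised by the para silyloxy group, ionises and is reduced to CH2 with release of C9–OH, whereas the C2–O1 bond next to the tosyloxy-substituted ring should stay closed and C2, C3 and C4 are untouched.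

Step 14
Reactants: 24 silyl ether
Product: 25 {(2R,3S,4S)-4-(4-hydroxy-3-methoxybenzyl)-2-[3-methoxy-4-(tosyloxy)phenyl]oxolan-3-yl}methanol
Conditions: Bu4NF, AcOH, THF, 0 °C
Reagents that add atoms: none
Why: Fluoride cleavage of an aryl silyl ether, buffered with acetic acid so that no phenoxide builds up, leaves sulfonate, alcohol and oxolane alone.

Step 15
Reactants: 25 aryl tosylate
Product: 26 [(2R,3S,4S)-4-(4-hydroxy-3-methoxybenzyl)-2-(4-hydroxy-3-methoxyphenyl)oxolan-3-yl]methanol ((2R,3S,4S)-lariciresinol)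
Conditions: Mg turnings, MeOH, rt; aq. NH4Cl
Reagents that add atoms: none
Why: Reductive desulfonylation by electron transfer from magnesium in methanol breaks the S–O bond of the aryl tosylate and frees the phenol at room temperature, conditions under which the benzylic C2–O1 bond and the three stereocentres should be safe.

Step 16
Reactants: 26 (2R,3S,4S)-lariciresinol; 27 4-hydroxybenzoic acid
Product: 28 agastinol, [(2R,3S,4S)-4-(4-hydroxy-3-methoxybenzyl)-2-(4-hydroxy-3-methoxyphenyl)oxolan-3-yl]methyl 4-hydroxybenzoate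
Conditions: PPh3, DIAD, THF, 0 °C to rt
Reagents that add atoms: none
Why: Mitsunobu esterification is chemoselective without protecting groups, because only the aliphatic C9 hydroxyl forms an alkoxyphosphonium ion and only the carboxylic acid, far more acidic than the three phenols, is deprotonated to act as nucleophile, and substitution at the achiral C9H2 affects no stereocentre.

Compound list
1 | vanillin | COc1cc(C=O)ccc1O | starting material
2 | 4-formyl-2-methoxyphenyl 4-methylbenzenesulfonate | COc1cc(C=O)ccc1OS(=O)(=O)c1ccc(C)cc1 | intermediate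
3 | (R)-4-benzyl-1,3-oxazolidin-2-one | O=C1N[C@H](Cc2ccccc2)CO1 | starting material
4 | methyl 4-chloro-4-oxobutanoate | COC(=O)CCC(=O)Cl | starting material
5 | N-lithio derivative of 3 (not isolated) | [Li]N1C(=O)OC[C@H]1Cc1ccccc1 | intermediate
6 | methyl 4-[(4R)-4-benzyl-2-oxo-1,3-oxazolidin-3-yl]-4-oxobutanoate | COC(=O)CCC(=O)N1C(=O)OC[C@H]1Cc1ccccc1 | intermediate
7 | (Z)-dibutylboron enolate of 6 (not isolated) | CCCCB(CCCC)O/C(=C\CC(=O)OC)N1C(=O)OC[C@H]1Cc1ccccc1 | intermediate
8 | methyl (3R)-3-{(R)-hydroxy[3-methoxy-4-(tosyloxy)phenyl]methyl}-4-[(4R)-4-benzyl-2-oxo-1,3-oxazolidin-3-yl]-4-oxobutanoate, syn aldol (not isolated) | COC(=O)C[C@H]([C@@H](O)c1ccc(OS(=O)(=O)c2ccc(C)cc2)c(OC)c1)C(=O)N1C(=O)OC[C@H]1Cc1ccccc1 | intermediate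
9 | (4R)-4-benzyl-3-({(2R,3R)-2-[3-methoxy-4-(tosyloxy)phenyl]-5-oxooxolan-3-yl}carbonyl)-1,3-oxazolidin-2-one, 2,3-trans | C1C(=O)O[C@@H](c2ccc(OS(=O)(=O)c3ccc(C)cc3)c(OC)c2)[C@@H]1C(=O)N1C(=O)OC[C@H]1Cc1ccccc1 | intermediate
10 | (2R,3R)-2-[3-methoxy-4-(tosyloxy)phenyl]-5-oxooxolane-3-carboperoxoic acid (not isolated) | C1C(=O)O[C@@H](c2ccc(OS(=O)(=O)c3ccc(C)cc3)c(OC)c2)[C@@H]1C(=O)OO | intermediate
11 | (2R,3R)-2-[3-methoxy-4-(tosyloxy)phenyl]-5-oxooxolane-3-carboxylic acid | C1C(=O)O[C@@H](c2ccc(OS(=O)(=O)c3ccc(C)cc3)c(OC)c2)[C@@H]1C(=O)O | intermediate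
12 | (4S,5R)-4-(hydroxymethyl)-5-[3-methoxy-4-(tosyloxy)phenyl]oxolan-2-one | C1C(=O)O[C@@H](c2ccc(OS(=O)(=O)c3ccc(C)cc3)c(OC)c2)[C@@H]1CO | intermediate
13 | 4-[(tert-butyldimethylsilyl)oxy]-3-methoxybenzaldehyde | COc1cc(C=O)ccc1O[Si](C)(C)C(C)(C)C | intermediate
14 | {4-[(tert-butyldimethylsilyl)oxy]-3-methoxyphenyl}methanol | COc1cc(CO)ccc1O[Si](C)(C)C(C)(C)C | intermediate
15 | 4-[(tert-butyldimethylsilyl)oxy]-3-methoxybenzyl 2,2,2-trichloroacetimidate | COc1cc(COC(=N)C(Cl)(Cl)Cl)ccc1O[Si](C)(C)C(C)(C)C | intermediate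
16 | (4S,5R)-4-[({4-[(tert-butyldimethylsilyl)oxy]-3-methoxybenzyl}oxy)methyl]-5-[3-methoxy-4-(tosyloxy)phenyl]oxolan-2-one | C1C(=O)O[C@@H](c2ccc(OS(=O)(=O)c3ccc(C)cc3)c(OC)c2)[C@@H]1COCc1ccc(O[Si](C)(C)C(C)(C)C)c(OC)c1 | intermediate
17 | lithium enolate of 16 (not isolated) | C1=C(O[Li])O[C@@H](c2ccc(OS(=O)(=O)c3ccc(C)cc3)c(OC)c2)[C@@H]1COCc1ccc(O[Si](C)(C)C(C)(C)C)c(OC)c1 | intermediate
18 | C4-trifluoroacetyl derivative of 16, C4 epimers or enol (not isolated) | FC(F)(F)C(=O)C1C(=O)O[C@@H](c2ccc(OS(=O)(=O)c3ccc(C)cc3)c(OC)c2)[C@@H]1COCc1ccc(O[Si](C)(C)C(C)(C)C)c(OC)c1 | intermediate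
19 | (4S,5R)-3-diazo-4-[({4-[(tert-butyldimethylsilyl)oxy]-3-methoxybenzyl}oxy)methyl]-5-[3-methoxy-4-(tosyloxy)phenyl]oxolan-2-one, 2,3-trans (key-step precursor) | [N-]=[N+]=C1C(=O)O[C@@H](c2ccc(OS(=O)(=O)c3ccc(C)cc3)c(OC)c2)[C@@H]1COCc1ccc(O[Si](C)(C)C(C)(C)C)c(OC)c1 | intermediate
20 | rhodium carbenoid at C4, the Rh2(OAc)4 core abbreviated to one Rh atom (not isolated) | [Rh]=C1C(=O)O[C@@H](c2ccc(OS(=O)(=O)c3ccc(C)cc3)c(OC)c2)[C@@H]1COCc1ccc(O[Si](C)(C)C(C)(C)C)c(OC)c1 | intermediate
21 | (1R,2S,5S,6R)-2-{4-[(tert-butyldimethylsilyl)oxy]-3-methoxyphenyl}-6-[3-methoxy-4-(tosyloxy)phenyl]-3,7-dioxabicyclo[3.3.0]octan-8-one, cis-fused, C2 aryl exo, C7' aryl endo (key-step product) | COc1cc([C@@H]5[C@@H]2C(=O)O[C@@H](c3ccc(OS(=O)(=O)c4ccc(C)cc4)c(OC)c3)[C@@H]2CO5)ccc1O[Si](C)(C)C(C)(C)C | intermediate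
22 | lactol of 21, both C5 anomers | COc1cc([C@@H]5[C@@H]2C(O)O[C@@H](c3ccc(OS(=O)(=O)c4ccc(C)cc4)c(OC)c3)[C@@H]2CO5)ccc1O[Si](C)(C)C(C)(C)C | intermediate
23 | cis-fused 2,6-diaryl-3,7-dioxabicyclo[3.3.0]octane with the configuration of 21 (not isolated) | COc1cc([C@@H]5[C@@H]2CO[C@@H](c3ccc(OS(=O)(=O)c4ccc(C)cc4)c(OC)c3)[C@@H]2CO5)ccc1O[Si](C)(C)C(C)(C)C | intermediate
24 | {(2R,3S,4S)-4-{4-[(tert-butyldimethylsilyl)oxy]-3-methoxybenzyl}-2-[3-methoxy-4-(tosyloxy)phenyl]oxolan-3-yl}methanol | COc1cc(C[C@@H]2CO[C@@H](c3ccc(OS(=O)(=O)c4ccc(C)cc4)c(OC)c3)[C@@H]2CO)ccc1O[Si](C)(C)C(C)(C)C | intermediate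
25 | {(2R,3S,4S)-4-(4-hydroxy-3-methoxybenzyl)-2-[3-methoxy-4-(tosyloxy)phenyl]oxolan-3-yl}methanol | COc1cc(C[C@@H]2CO[C@@H](c3ccc(OS(=O)(=O)c4ccc(C)cc4)c(OC)c3)[C@@H]2CO)ccc1O | intermediate
26 | (2R,3S,4S)-lariciresinol | COc1cc(C[C@@H]2CO[C@@H](c3ccc(O)c(OC)c3)[C@@H]2CO)ccc1O | intermediate
27 | 4-hydroxybenzoic acid | OC(=O)c1ccc(O)cc1 | starting material
28 | agastinol | COc1cc(C[C@@H]2CO[C@@H](c3ccc(O)c(OC)c3)[C@@H]2COC(=O)c2ccc(O)cc2)ccc1O | target

Total step count: 16.
Longest linear sequence: 12 steps (steps 1, 3, 4, 5, 9, 10, 11, 12, 13, 14, 15, 16, from vanillin; the branch that starts with step 2 is equally long).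

Steps most likely to fail

Step 11. Migration of the C3 hydrogen to the carbenoid carbon, or carbene dimerisation, may outrun the insertion.
- The fallback sets out from 12 and 14 and returns at 24. It makes C4–C7' by enolate alkylation and corrects C4 by kinetic protonation.
- Alcohol 12 is silylated (Et3SiCl, imidazole, CH2Cl2) to triethylsilyl ether F1. Alcohol 14 is turned by an Appel reaction (CBr4, PPh3, CH2Cl2, 0 °C) into benzyl bromide F2.
- The lithium enolate of F1 (LiN(SiMe3)2, THF, −78 °C) should be alkylated by F2 on the face opposite the C9 arm, giving 3,4-trans benzyl lactone F3.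
- Renewed enolisation and a quench at −78 °C with a bulky proton source (2,6-di-tert-butyl-4-methylphenol) delivers the proton to that same open face. This should turn the benzyl group cis to C9, giving 3,4-cis benzyl lactone F4.
- iBu2AlH (CH2Cl2, −78 °C) then gives lactol F5. Et3SiH/BF3·OEt2 at −78 °C gives oxolane silyl ether F6, and PPTS in MeOH removes the triethylsilyl group to reach 24.

Step 13. The C7' cation may lose the C4 proton before hydride arrives, which would blur the C4 configuration, or the opening may stall after the lactol reduction. Loss of the aryl silyl group here would be harmless, since step 14 removes it anyway.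
- The fallback sets out from 22 and returns at 24. It replaces hydride capture by sulfur capture followed by radical desulfurisation.
- The silane reduction is stopped at −78 °C and furofuran 23 is isolated.
- PhSH with BF3·OEt2 (CH2Cl2, −40 °C) opens the C7'–O bond. The thiol is a much faster cation trap than the silane and should give benzylic sulfide F7.
- Bu3SnH with AIBN (toluene, 90 °C) then replaces sulfur by hydrogen through a benzylic radical that cannot disturb C4.

Step 16. Competing O-alkylation of a phenol, or self-condensation of the hydroxy acid, may erode the chemoselectivity.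
- The fallback sets out from 26 and returns at 28, and it uses transient acetates.
- Ac2O in cold aqueous NaOH acetylates only the phenoxides, giving diacetate F8.
- Steglich esterification (EDC·HCl, DMAP, CH2Cl2) with commercial 4-acetoxybenzoic acid gives triacetate F9.
- Pyrrolidine (CH2Cl2, 0 °C) aminolyses the three aryl acetates far faster than the alkyl benzoate and should release 28.

Further compounds
F1 | step 11 | (4S,5R)-5-[3-methoxy-4-(tosyloxy)phenyl]-4-[(triethylsilyloxy)methyl]oxolan-2-one | C1C(=O)O[C@@H](c2ccc(OS(=O)(=O)c3ccc(C)cc3)c(OC)c2)[C@@H]1CO[Si](CC)(CC)CC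
F2 | step 11 | 4-[(tert-butyldimethylsilyl)oxy]-3-methoxybenzyl bromide | COc1cc(CBr)ccc1O[Si](C)(C)C(C)(C)C
F3 | step 11 | 2,3-trans-3,4-trans C4-benzyl lactone (C4 epimer of F4) | COc1cc(C[C@H]2C(=O)O[C@@H](c3ccc(OS(=O)(=O)c4ccc(C)cc4)c(OC)c3)[C@@H]2CO[Si](CC)(CC)CC)ccc1O[Si](C)(C)C(C)(C)C
F4 | step 11 | 2,3-trans-3,4-cis C4-benzyl lactone | COc1cc(C[C@@H]2C(=O)O[C@@H](c3ccc(OS(=O)(=O)c4ccc(C)cc4)c(OC)c3)[C@@H]2CO[Si](CC)(CC)CC)ccc1O[Si](C)(C)C(C)(C)C
F5 | step 11 | lactol of F4, both C5 anomers | COc1cc(C[C@@H]2C(O)O[C@@H](c3ccc(OS(=O)(=O)c4ccc(C)cc4)c(OC)c3)[C@@H]2CO[Si](CC)(CC)CC)ccc1O[Si](C)(C)C(C)(C)C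
F6 | step 11 | C9 triethylsilyl ether of 24 | COc1cc(C[C@@H]2CO[C@@H](c3ccc(OS(=O)(=O)c4ccc(C)cc4)c(OC)c3)[C@@H]2CO[Si](CC)(CC)CC)ccc1O[Si](C)(C)C(C)(C)C
F7 | step 13 | C7'-phenylsulfanyl derivative of 24, C7' epimers | COc1cc(C(Sc5ccccc5)[C@@H]2CO[C@@H](c3ccc(OS(=O)(=O)c4ccc(C)cc4)c(OC)c3)[C@@H]2CO)ccc1O[Si](C)(C)C(C)(C)C
F8 | step 16 | di-O-acetyl derivative of 26 (both phenols acetylated, C9–OH free) | COc1cc(C[C@@H]2CO[C@@H](c3ccc(OC(C)=O)c(OC)c3)[C@@H]2CO)ccc1OC(C)=O
F9 | step 16 | tri-O-acetylagastinol | COc1cc(C[C@@H]2CO[C@@H](c3ccc(OC(C)=O)c(OC)c3)[C@@H]2COC(=O)c2ccc(OC(C)=O)cc2)ccc1OC(C)=O
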